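**Plan**

- Retrosynthesis: the diaryl ether C–O bond on ring B is cut first (depsidone to depside), then the depside ester C(=O)–O bond, giving a ring A salicylic acid and a ring B hydroxyphthalide. The formyl C–C bond of ring A leads back to methyl orsellinate, and the benzylic C–O bonds and lactone of ring B lead back to atraric acid.
- Forward: the ring A acid is made by formylation, O-methylation and ester cleavage. The ring B phthalide is made by acetylation, threefold benzylic bromination and methanolysis, which closes the five-membered lactone. Esterification joins the rings, oxidation closes the seven-membered ring, and deprotection frees the lactol.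
- Enabling feature: in ring B the carbon that carries the ether oxygen is para to the free phenol and ortho to the ester oxygen. In the depside it is the only aromatic C–H of ring B, so oxidation of that phenol activates exactly this carbon while the ester holds the ring A hydroxyl over it.
- Stereochemistry: the lactol carbon is the only stereocentre and equilibrates through the open formyl acid. It is therefore set last, by seeded attrition-enhanced crystallisation of the (S) form.

Key step: step 8

Assumption: the lactol carbon epimerises in solution by ring–chain tautomerism, so the (S) configuration is defined for the crystalline solid only, and the racemic lactol is taken to crystallise as a conglomerate.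

**Route**

Step 1
Reactants: 1 methyl orsellinate (methyl 2,4-dihydroxy-6-methylbenzoate)
Product: 3 methyl haematommate (methyl 3-formyl-2,4-dihydroxy-6-methylbenzoate), via chloro ether 2 (not isolated)
Conditions: Cl2CHOMe (1.2 equiv), TiCl4 (2.5 equiv), CH2Cl2, −10 to 0 °C; then 1 M HCl (aq)
Reagents that add atoms: dichloromethyl methyl ether, COC(Cl)Cl; water, O
Why: Rieche formylation of the titanium-bound resorcinol should occur at C3, the carbon ortho to both hydroxyls, to give chloro ether 2, which is hydrolysed on work-up, the 5-formyl isomer being the expected minor product to be removed by crystallisation.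

Step 2
Reactants: 3 methyl haematommate
Product: 4 methyl 3-formyl-2-hydroxy-4-methoxy-6-methylbenzoate
Conditions: MeI (1.1 equiv), K2CO3 (1.1 equiv), acetone, 40 °C
Reagents that add atoms: iodomethane, CI
Why: Williamson etherification should take place only at the 4-hydroxyl, which is the more acidic and accessible phenol, because the 2-hydroxyl is locked between the ester and formyl carbonyls by hydrogen bonding.

Step 3
Reactants: 4 methyl 3-formyl-2-hydroxy-4-methoxy-6-methylbenzoate
Product: 6 3-formyl-2-hydroxy-4-methoxy-6-methylbenzoic acid, via acylium ion 5 (not isolated)
Conditions: conc. H2SO4, 0 °C to rt; then ice–water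
Reagents that add atoms: water, O
Why: unimolecular acid-catalysed acyl cleavage (AAc1) of a 2,6-disubstituted, oxygen-rich benzoate should give acylium ion 5, which water converts to the acid on quenching, so the hindered ester is cleaved without base and the aryl methyl ether and aldehyde are left alone.

Step 4
Reactants: 7 atraric acid (methyl 2,4-dihydroxy-3,6-dimethylbenzoate)
Product: 8 methyl 2,4-diacetoxy-3,6-dimethylbenzoate
Conditions: Ac2O, pyridine, DMAP (cat.), rt
Reagents that add atoms: acetic anhydride, CC(=O)OC(C)=O
Why: DMAP-catalysed O-acetylation of both phenols lowers the electron density of the ring so that the following bromination attacks the side chains and not C5.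

Step 5
Reactants: 8 methyl 2,4-diacetoxy-3,6-dimethylbenzoate
Product: 9 methyl 2,4-diacetoxy-3-(bromomethyl)-6-(dibromomethyl)benzoate
Conditions: NBS (3.3 equiv, in portions), AIBN (cat.), PhCF3, 85 °C
Reagents that add atoms: N-bromosuccinimide, O=C1CCC(=O)N1Br
Why: in this Wohl–Ziegler bromination the C6 methyl, with one ortho substituent, should take two bromines as o-toluates do, while the C3 methyl, flanked by two acetoxy groups, should stop at the monobromide because a second hydrogen abstraction there is sterically retarded.

Step 6
Reactants: 9 methyl 2,4-diacetoxy-3-(bromomethyl)-6-(dibromomethyl)benzoate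
Product: 11 racemic 5,7-dihydroxy-3-methoxy-6-(methoxymethyl)-3H-isobenzofuran-1-one, via bromophthalide 10 (not isolated)
Conditions: MeOH, 80 °C (sealed vessel)
Reagents that add atoms: methanol, CO
Why: in this solvolysis cascade the ester carbonyl should capture the α-bromobenzyl cation of the CHBr2 group with loss of bromomethane to give bromophthalide 10, after which methanol replaces both remaining benzylic bromides (SN1) and the HBr set free catalyses transesterification of the two aryl acetates.

Step 7
Reactants: 6 3-formyl-2-hydroxy-4-methoxy-6-methylbenzoic acid; 11 racemic 5,7-dihydroxy-3-methoxy-6-(methoxymethyl)-3H-isobenzofuran-1-one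
Product: 13 racemic depside 7-hydroxy-3-methoxy-6-(methoxymethyl)-1-oxo-1,3-dihydroisobenzofuran-5-yl 3-formyl-2-hydroxy-4-methoxy-6-methylbenzoate, via acyl trifluoroacetate 12 (not isolated)
Conditions: (CF3CO)2O, toluene, 0 °C to rt
Reagents that add atoms: none
Why: mixed-anhydride esterification with trifluoroacetic anhydride, the usual way to depsides, should activate 6 as 12 and acylate the free 5-hydroxyl of 11, while the 7-hydroxyl (hydrogen-bonded to the lactone carbonyl, two ortho substituents) and the chelated ring A hydroxyl stay free.

Step 8
Reactants: 13 racemic depside
Product: 16 racemic depsidone (ring A 4-methoxy; ring B 7-hydroxyl free; methoxymethyl group and 3-methoxyphthalide kept), via aryloxyiodane 14 (not isolated), via dienone 15 (not isolated)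
Conditions: PhI(OCOCF3)2 (1.05 equiv, slow addition), (CF3)2CHOH/CH2Cl2 (1:4), 5 mM, −20 °C
Reagents that add atoms: none
Why: Proposed new method: ligand exchange of the ring B phenol of 13 on trivalent iodine should give aryloxy-λ3-iodane 14, whose ring carbon para to oxygen (C4 of the phthalide) becomes electrophilic as iodobenzene departs, so that the ester-tethered ring A hydroxyl adds there to give dienone 15, which tautomerises to phenol 16. The closest known reactions are hypervalent-iodine para C–O functionalisations of phenols (quinol ethers, quinone monoketals, spirolactones) and one-electron para C–O phenol couplings as in poly(phenylene ether) formation, whereas a diaryl ether closure of a depside by this route has not been shown. The seven-membered ring closes by attack of the tethered oxygen on a trigonal ring carbon, a 7-endo-trig closure when counted through the C4=C5 bond of ring B, which Baldwin's rules allow. No stereocentre is formed, and the existing acetal carbon is not touched. The step needs chemoselective oxidation of ring B, which should follow because the ring A phenol is doubly hydrogen-bonded and has carbonyl-bearing carbons at both ortho positions where positive charge would develop, whereas ring B has only one, and regioselectivity is fixed because C4 is the only unsubstituted carbon conjugated with the ring B phenol. High dilution, the weakly nucleophilic fluoroalcohol and slow addition of one equivalent of oxidant should favour capture by the tether over capture by solvent and limit further oxidation of 16, which has no internal nucleophile left.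

Step 9
Reactants: 16 racemic depsidone
Product: 18 racemic salazinic acid (the target constitution with the lactol carbon as both enantiomers), via dichloride 17 (not isolated)
Conditions: BCl3 (6 equiv), CH2Cl2, −78 to 0 °C; then THF/H2O, 40 °C
Reagents that add atoms: water, O
Why: Lewis acid ether cleavage with BCl3 should remove the ring A methyl ether through chelation to the neighbouring formyl group and turn the benzylic methyl ether and the methoxyphthalide acetal into the chlorides of 17, which water then hydrolyses (SN1, assisted by the ortho phenol and the ring oxygen) to the hydroxymethyl group and the lactol while the hindered depsidone ester survives.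

Step 10
Reactants: 18 racemic salazinic acid
Product: 19 (S)-salazinic acid, the (S)-lactol
Conditions: slurry in acetone/H2O (9:1), AcOH (cat.), glass beads, vigorous stirring, 25 °C, seeded with (S) crystals; filtration
Reagents that add atoms: none
Why: attrition-enhanced deracemisation (Viedma ripening) of a conglomerate should convert the whole solid into the crystal form of the (S) seed, because the lactol carbon racemises in solution through ring–chain tautomerism to the achiral formyl acid, as is known for ring–chain tautomeric hydroxyisoindolinones, and this sets the stereocentre.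

**Compound list**

1 | methyl orsellinate (methyl 2,4-dihydroxy-6-methylbenzoate) | COC(=O)c1c(C)cc(O)cc1O | starting material
2 | methyl 3-[chloro(methoxy)methyl]-2,4-dihydroxy-6-methylbenzoate (titanium-bound in the flask) | COC(=O)c1c(C)cc(O)c(C(Cl)OC)c1O | intermediate (not isolated)
3 | methyl haematommate (methyl 3-formyl-2,4-dihydroxy-6-methylbenzoate) | COC(=O)c1c(C)cc(O)c(C=O)c1O | intermediate
4 | methyl 3-formyl-2-hydroxy-4-methoxy-6-methylbenzoate | COC(=O)c1c(C)cc(OC)c(C=O)c1O | intermediate
5 | 3-formyl-2-hydroxy-4-methoxy-6-methylbenzoylium hydrogen sulfate | Cc1cc(OC)c(C=O)c(O)c1C#[O+].OS(=O)(=O)[O-] | intermediate (not isolated)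
6 | 3-formyl-2-hydroxy-4-methoxy-6-methylbenzoic acid | Cc1cc(OC)c(C=O)c(O)c1C(=O)O | intermediate
7 | atraric acid (methyl 2,4-dihydroxy-3,6-dimethylbenzoate) | COC(=O)c1c(C)cc(O)c(C)c1O | starting material
8 | methyl 2,4-diacetoxy-3,6-dimethylbenzoate | COC(=O)c1c(C)cc(OC(C)=O)c(C)c1OC(C)=O | intermediate
9 | methyl 2,4-diacetoxy-3-(bromomethyl)-6-(dibromomethyl)benzoate | COC(=O)c1c(C(Br)Br)cc(OC(C)=O)c(CBr)c1OC(C)=O | intermediate
10 | racemic 5,7-diacetoxy-3-bromo-6-(bromomethyl)-3H-isobenzofuran-1-one | CC(=O)Oc1cc2C(Br)OC(=O)c2c(OC(C)=O)c1CBr | intermediate (not isolated)
11 | racemic 5,7-dihydroxy-3-methoxy-6-(methoxymethyl)-3H-isobenzofuran-1-one | COCc1c(O)cc2C(OC)OC(=O)c2c1O | intermediate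
12 | 3-formyl-2-hydroxy-4-methoxy-6-methylbenzoic trifluoroacetic anhydride | Cc1cc(OC)c(C=O)c(O)c1C(=O)OC(=O)C(F)(F)F | intermediate (not isolated)
13 | racemic depside: 7-hydroxy-3-methoxy-6-(methoxymethyl)-1-oxo-1,3-dihydroisobenzofuran-5-yl 3-formyl-2-hydroxy-4-methoxy-6-methylbenzoate | Cc1cc(OC)c(C=O)c(O)c1C(=O)Oc1cc2C(OC)OC(=O)c2c(O)c1COC | intermediate
14 | racemic aryloxy-λ3-iodane: the 7-oxygen of 13 bound to iodine that also carries phenyl and trifluoroacetate | Cc1cc(OC)c(C=O)c(O)c1C(=O)Oc1cc2C(OC)OC(=O)c2c(OI(c3ccccc3)OC(=O)C(F)(F)F)c1COC | intermediate (not isolated)
15 | cyclohexa-2,5-dienone tautomer of 16 (former phthalide C4 is sp3 and bears H and the new ether oxygen; mixture of diastereomers) | Cc1cc(OC)c(C=O)c2c1C(=O)OC1=C(COC)C(=O)C3=C(C1O2)C(OC)OC3=O | intermediate (not isolated)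
16 | racemic depsidone: the dibenzo[b,e][1,4]dioxepin-11-one from 13, with ring A 4-methoxy, 3-formyl and 6-methyl groups and ring B free 7-hydroxyl, 6-methoxymethyl group and fused 3-methoxyphthalide | Cc1cc(OC)c(C=O)c2c1C(=O)Oc1c(COC)c(O)c3c(c1O2)C(OC)OC3=O | intermediate
17 | racemic dichloride: 16 with ring A hydroxyl free, chloromethyl in place of methoxymethyl and 3-chlorophthalide in place of 3-methoxyphthalide | Cc1cc(O)c(C=O)c2c1C(=O)Oc1c(CCl)c(O)c3c(c1O2)C(Cl)OC3=O | intermediate (not isolated)
18 | racemic salazinic acid | Cc1cc(O)c(C=O)c2c1C(=O)Oc1c(CO)c(O)c3c(c1O2)C(O)OC3=O | intermediate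
19 | (S)-salazinic acid, (S) at the lactol carbon | Cc1cc(O)c(C=O)c2c1C(=O)Oc1c(CO)c(O)c3c(c1O2)[C@@H](O)OC3=O | target

**Summary**

Total steps: 10. Longest linear sequence: 7 steps (steps 1–3 or steps 4–6, followed by steps 7–10).

Steps most likely to fail:

1. Step 8 (oxidative ring closure). The product phenol is more electron-rich than the depside and may be oxidised further, and solvent or trifluoroacetate may capture the activated ring before the hindered, hydrogen-bonded ring A hydroxyl does. Fallback with known chemistry: the ether bond is made by copper catalysis on a pre-brominated ring B. Setting out from 11, NBS in MeCN at 0 °C should brominate the only free ring position to give racemic 4-bromo-5,7-dihydroxy-3-methoxy-6-(methoxymethyl)-3H-isobenzofuran-1-one F1. Esterification of F1 with acid 6 under the conditions of step 7 should give the racemic bromo depside 4-bromo-7-hydroxy-3-methoxy-6-(methoxymethyl)-1-oxo-1,3-dihydroisobenzofuran-5-yl 3-formyl-2-hydroxy-4-methoxy-6-methylbenzoate F2. Intramolecular Ullmann etherification (CuI, N,N-dimethylglycine, Cs2CO3, dioxane, 90 °C) then closes the seven-membered ring and rejoins the route at 16.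

2. Step 5 (threefold bromination). The bromine may be distributed wrongly between the two benzylic carbons, by a second bromination at the hindered C3 carbon or by incomplete bromination at C6. Fallback: the C3 carbon is introduced already oxygenated, so that only one methyl group is left to brominate. Setting out from 3, reduction of the formyl group (NaBH4, THF, 0 °C, AcOH quench) should give methyl 2,4-dihydroxy-3-(hydroxymethyl)-6-methylbenzoate F3. Acetylation (Ac2O, pyridine, DMAP) gives methyl 2,4-diacetoxy-3-(acetoxymethyl)-6-methylbenzoate F4. Wohl–Ziegler dibromination (NBS, 2.2 equiv, AIBN, PhCF3, 85 °C) gives methyl 2,4-diacetoxy-3-(acetoxymethyl)-6-(dibromomethyl)benzoate F5. Acidic methanolysis (MeOH, HCl cat., 80 °C) closes the methoxyphthalide, removes the aryl acetates and exchanges the benzylic acetate for the methyl ether, rejoining the route at 11 and replacing steps 4 to 6.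

3. Step 10 (deracemisation). The racemate may crystallise as a racemic compound and not as a conglomerate, so that grinding brings no enrichment. Fallback: setting out from 18, the enantiomers are separated by preparative chromatography on a cellulose tris(3,5-dimethylphenylcarbamate) phase with a cold, alcohol-free eluent. The (S) fraction is evaporated cold to give 19, and the (R) fraction is racemised in wet acetone with a trace of acid and recycled. This detour makes no new compound (F0).

Further compounds
F1 | step 8 | racemic 4-bromo-5,7-dihydroxy-3-methoxy-6-(methoxymethyl)-3H-isobenzofuran-1-one | COCc1c(O)c(Br)c2C(OC)OC(=O)c2c1O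
F2 | step 8 | racemic 4-bromo-7-hydroxy-3-methoxy-6-(methoxymethyl)-1-oxo-1,3-dihydroisobenzofuran-5-yl 3-formyl-2-hydroxy-4-methoxy-6-methylbenzoate | Cc1cc(OC)c(C=O)c(O)c1C(=O)Oc1c(Br)c2C(OC)OC(=O)c2c(O)c1COC
F3 | step 5 | methyl 2,4-dihydroxy-3-(hydroxymethyl)-6-methylbenzoate | COC(=O)c1c(C)cc(O)c(CO)c1O
F4 | step 5 | methyl 2,4-diacetoxy-3-(acetoxymethyl)-6-methylbenzoate | COC(=O)c1c(C)cc(OC(C)=O)c(COC(C)=O)c1OC(C)=O
F5 | step 5 | methyl 2,4-diacetoxy-3-(acetoxymethyl)-6-(dibromomethyl)benzoate | COC(=O)c1c(C(Br)Br)cc(OC(C)=O)c(COC(C)=O)c1OC(C)=O
F0 | step 10 | none | none
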